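**Retrosynthetic overview**

1. Target ⇒ its C-9 silyl ether ⇒ seco aryl iodide/acrylamide: the 21-membered ring is closed last by an intramolecular Heck reaction that makes the (E)-cinnamamide.
2. Seco compound ⇒ diaryl ether phenol + (S)-α-aryloxy aldehyde: the C7–aryl bond comes from para-hydroxyalkylation of the phenolate, with C-7 set by Felkin–Anh induction from C-8.
3. Diaryl ether phenol ⇒ 2-aryloxy-6-methoxybenzaldehyde by an oxidative 1,2-shift of the aryl group from carbon to oxygen (Dakin type). The formyl group first activates both SNAr etherifications of 2,6-difluorobenzaldehyde, then becomes the phenolic oxygen that later directs the C–C bond formation.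
4. Aldehyde ⇒ ester ⇒ Grandberg tryptamine synthesis and N-acryloylation of an arylhydrazine ⇒ 4-aminophenol + methyl (R)-glycerate (Mitsunobu inversion sets C-8).
5. Ring order: the two benzene rings are bought and joined as the diaryl ether first, the indole ring is built second, the macrocycle is closed last.

Assumption: C-7 is the benzylic carbinol carbon, C-8 the aryloxy-bearing carbon and C-9 the CH2OH carbon; the target is (7R,8S,E), that is erythro; methyl (R)-glycerate and 4-chlorobutanal are bought as such.

**Route**

Step 1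
Reactants: 1 1,3-difluorobenzene
Product: 3 2,6-difluorobenzaldehyde, via 2,6-difluorophenyllithium 2 (not isolated)
Conditions: n-BuLi, THF, −78 °C; DMF, −78 → 0 °C; aq. HCl
Reagents that add atoms: N,N-dimethylformamide, CN(C)C=O
Why: Directed ortho-lithiation: the C–H flanked by two fluorines is by far the most acidic, so deprotonation is regiospecific and the aryllithium is formylated by DMF.

Step 2
Reactants: 3 2,6-difluorobenzaldehyde; 4 4-iodophenol
Product: 6 2-(4-iodophenoxy)-6-methoxybenzaldehyde, via 2-fluoro-6-(4-iodophenoxy)benzaldehyde 5 (not isolated)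
Conditions: 4 (1.0 equiv), K2CO3, DMSO, 40 °C; then NaOMe/MeOH, 60 °C
Reagents that add atoms: sodium methoxide, [Na+].[O-]C
Why: Sequential nucleophilic aromatic substitution (SNAr): the ortho-formyl group activates both C–F bonds, the limiting phenoxide displaces the first fluoride and the stronger nucleophile methoxide then displaces the second, less activated fluoride in the same pot.

Step 3
Reactants: 6 2-(4-iodophenoxy)-6-methoxybenzaldehyde
Product: 8 2-(4-iodophenoxy)-6-methoxyphenol, via aryl formate 7 (not isolated)
Conditions: 30% H2O2, cat. H2SO4, MeOH, rt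
Reagents that add atoms: hydrogen peroxide, OO
Why: Dakin-type Baeyer–Villiger oxidation: the peroxy hemiacetal (Criegee adduct) of the electron-rich aldehyde undergoes a 1,2-shift of the aryl group from carbon to oxygen (aryl migrates in preference to hydride because of the two ortho oxygen donors) and the aryl formate is methanolysed in the flask, so the formyl group that activated both etherifications becomes the phenolic oxygen of ring A.

Step 4
Reactants: 9 methyl (R)-2,3-dihydroxypropanoate
Product: 10 methyl (R)-3-[(tert-butyldiphenylsilyl)oxy]-2-hydroxypropanoate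
Conditions: TBDPSCl, imidazole, CH2Cl2, 0 °C → rt
Reagents that add atoms: tert-butyl(chloro)diphenylsilane, CC(C)(C)[Si](Cl)(c1ccccc1)c1ccccc1
Why: Silyl ether formation: the bulky silyl chloride reacts only at the primary hydroxyl and the stereocentre is not involved.

Step 5
Reactants: 10 methyl (R)-3-[(tert-butyldiphenylsilyl)oxy]-2-hydroxypropanoate; 11 4-aminophenol
Product: 12 methyl (S)-2-(4-aminophenoxy)-3-[(tert-butyldiphenylsilyl)oxy]propanoate
Conditions: PPh3, DIAD, THF, 0 °C → rt
Reagents that add atoms: none
Why: Mitsunobu etherification: only the phenolic O–H (pKa about 10) is acidic enough to act as the pronucleophile so the aniline nitrogen is left alone, and SN2 attack on the alkoxyphosphonium ion inverts C-2 from R to S, which fixes the S configuration of C-8 of the target.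

Step 6
Reactants: 12 methyl (S)-2-(4-aminophenoxy)-3-[(tert-butyldiphenylsilyl)oxy]propanoate
Product: 14 methyl (S)-3-[(tert-butyldiphenylsilyl)oxy]-2-(4-hydrazinylphenoxy)propanoate hydrochloride, via arenediazonium chloride 13 (not isolated)
Conditions: NaNO2, 3 M HCl, MeCN/H2O, −5 °C; then SnCl2·2H2O, 0 °C
Reagents that add atoms: sodium nitrite, [Na+].[O-]N=O; hydrogen chloride, Cl
Why: Diazotisation followed by tin(II) chloride reduction turns the aniline into the arylhydrazine under cold acidic conditions that leave the ester, the silyl ether and the stereocentre untouched.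

Step 7
Reactants: 14 methyl (S)-3-[(tert-butyldiphenylsilyl)oxy]-2-(4-hydrazinylphenoxy)propanoate hydrochloride; 15 4-chlorobutanal; 16 acryloyl chloride
Product: 18 methyl (S)-2-{[3-(2-acrylamidoethyl)-1H-indol-5-yl]oxy}-3-[(tert-butyldiphenylsilyl)oxy]propanoate, via tryptamine ester 17 (not isolated)
Conditions: 15, Na2HPO4, MeOH/H2O, reflux; concentrate; NaHCO3 aq./EtOAc, 16, 0 °C
Reagents that add atoms: none
Why: Grandberg variant of the Fischer indole synthesis: hydrazone formation, displacement of chloride by the hydrazine nitrogen, [3,3]-shift of the ene-hydrazine and ring opening of the aminal give the 5-alkoxytryptamine whose side-chain nitrogen is the former terminal hydrazine nitrogen (the para substituent allows only the 5-substituted indole), and Schotten–Baumann acylation then makes the acrylamide.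

Step 8
Reactants: 18 methyl (S)-2-{[3-(2-acrylamidoethyl)-1H-indol-5-yl]oxy}-3-[(tert-butyldiphenylsilyl)oxy]propanoate
Product: 19 N-{2-[5-({(S)-1-[(tert-butyldiphenylsilyl)oxy]-3-oxopropan-2-yl}oxy)-1H-indol-3-yl]ethyl}acrylamide
Conditions: DIBAL-H (2.5 equiv), CH2Cl2, −78 °C; MeOH, then aq. Rochelle salt; used crude
Reagents that add atoms: none
Why: Partial ester reduction with DIBAL-H: the aluminium hemiacetal of the α-aryloxy ester is stable at −78 °C and releases the aldehyde only on work-up, so there is no over-reduction, the secondary amide is inert at this temperature and the C-8 stereocentre is never exposed to base.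

Step 9
Reactants: 8 2-(4-iodophenoxy)-6-methoxyphenol; 19 N-{2-[5-({(S)-1-[(tert-butyldiphenylsilyl)oxy]-3-oxopropan-2-yl}oxy)-1H-indol-3-yl]ethyl}acrylamide
Product: 20 N-{2-[5-({(1R,2S)-3-[(tert-butyldiphenylsilyl)oxy]-1-hydroxy-1-[4-hydroxy-3-(4-iodophenoxy)-5-methoxyphenyl]propan-2-yl}oxy)-1H-indol-3-yl]ethyl}acrylamide
Conditions: 8 (2 equiv), KOt-Bu (1 equiv), 18-crown-6 (1 equiv), THF/toluene, −40 °C; then 19 (1 equiv), −40 → −20 °C; AcOH quench
Reagents that add atoms: none
Why: Proposed new method: the crown-ether-separated potassium phenolate of 8 is an aromatic dienolate whose two ortho carbons are blocked, so it adds through its para carbon to the aldehyde of 19 and the cyclohexadienone alkoxide re-aromatises irreversibly by proton transfer; with the non-chelating K+/18-crown-6 counter-ion and the bulky non-coordinating silyl ether the addition follows the polar Felkin–Anh model with the C8–OAr bond anti to the incoming nucleophile, which gives the 7,8-anti (erythro) adduct, that is 7R from 8S, while the 1:1 phenol/phenolate buffer at −40 °C is too weak a base to enolise the aldehyde; the closest known reactions are the base-mediated para-hydroxyalkylation of 2,6-disubstituted phenols with formaldehyde or glyoxylate (Lederer–Manasse type) and the diastereoselective ortho-hydroxyalkylation of metal phenolates with chiral α-alkoxy aldehydes, neither of which has been shown for para attack on an enolisable α-aryloxy aldehyde with 1,2-induction.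

Step 10
Reactants: 20 N-{2-[5-({(1R,2S)-3-[(tert-butyldiphenylsilyl)oxy]-1-hydroxy-1-[4-hydroxy-3-(4-iodophenoxy)-5-methoxyphenyl]propan-2-yl}oxy)-1H-indol-3-yl]ethyl}acrylamide
Product: 21 (7R,8S,E)-9-O-TBDPS-protected macrocycle
Conditions: Pd(OAc)2 (20 mol %), P(o-tol)3 (40 mol %), Et3N, MeCN/DMF, 1 mM (slow addition), 80 °C
Reagents that add atoms: none
Why: Intramolecular Mizoroki–Heck reaction: oxidative addition of the aryl iodide, syn insertion at the unsubstituted acrylamide terminus and syn β-hydride elimination give the (E)-cinnamamide and close the 21-membered ring under high dilution, and the weak amine base does not ionise the phenol so the benzylic carbinol is not epimerised.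

Step 11
Reactants: 21 (7R,8S,E)-9-O-TBDPS-protected macrocycle
Product: 22 CNP0276372.1
Conditions: TBAF, AcOH, THF, 0 °C → rt
Reagents that add atoms: none
Why: Fluoride-induced cleavage of the silyl ether (driven by the strong Si–F bond), buffered by acetic acid, frees the primary alcohol without touching the phenol, the benzylic alcohol or the acrylamide.

**Compound list**

1 | 1,3-difluorobenzene | Fc1cccc(F)c1 | starting material
2 | 2,6-difluorophenyllithium | [Li]c1c(F)cccc1F | intermediate (not isolated)
3 | 2,6-difluorobenzaldehyde | O=Cc1c(F)cccc1F | intermediate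
4 | 4-iodophenol | Oc1ccc(I)cc1 | starting material
5 | 2-fluoro-6-(4-iodophenoxy)benzaldehyde | O=Cc1c(F)cccc1Oc1ccc(I)cc1 | intermediate (not isolated)
6 | 2-(4-iodophenoxy)-6-methoxybenzaldehyde | COc1cccc(Oc2ccc(I)cc2)c1C=O | intermediate
7 | 2-(4-iodophenoxy)-6-methoxyphenyl formate | COc1cccc(Oc2ccc(I)cc2)c1OC=O | intermediate (not isolated)
8 | 2-(4-iodophenoxy)-6-methoxyphenol | COc1cccc(Oc2ccc(I)cc2)c1O | intermediate
9 | methyl (R)-2,3-dihydroxypropanoate (methyl D-glycerate) | COC(=O)[C@H](O)CO | starting material
10 | methyl (R)-3-[(tert-butyldiphenylsilyl)oxy]-2-hydroxypropanoate | COC(=O)[C@H](O)CO[Si](c1ccccc1)(c1ccccc1)C(C)(C)C | intermediate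
11 | 4-aminophenol | Nc1ccc(O)cc1 | starting material
12 | methyl (S)-2-(4-aminophenoxy)-3-[(tert-butyldiphenylsilyl)oxy]propanoate | COC(=O)[C@@H](Oc1ccc(N)cc1)CO[Si](c1ccccc1)(c1ccccc1)C(C)(C)C | intermediate
13 | 4-{[(S)-3-[(tert-butyldiphenylsilyl)oxy]-1-methoxy-1-oxopropan-2-yl]oxy}benzenediazonium chloride | COC(=O)[C@@H](Oc1ccc([N+]#N)cc1)CO[Si](c1ccccc1)(c1ccccc1)C(C)(C)C.[Cl-] | intermediate (not isolated)
14 | methyl (S)-3-[(tert-butyldiphenylsilyl)oxy]-2-(4-hydrazinylphenoxy)propanoate hydrochloride | COC(=O)[C@@H](Oc1ccc(NN)cc1)CO[Si](c1ccccc1)(c1ccccc1)C(C)(C)C.Cl | intermediate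
15 | 4-chlorobutanal | O=CCCCCl | starting material
16 | acryloyl chloride (prop-2-enoyl chloride) | C=CC(=O)Cl | starting material
17 | methyl (S)-2-{[3-(2-aminoethyl)-1H-indol-5-yl]oxy}-3-[(tert-butyldiphenylsilyl)oxy]propanoate | COC(=O)[C@@H](Oc1ccc2[nH]cc(CCN)c2c1)CO[Si](c1ccccc1)(c1ccccc1)C(C)(C)C | intermediate (not isolated)
18 | methyl (S)-2-{[3-(2-acrylamidoethyl)-1H-indol-5-yl]oxy}-3-[(tert-butyldiphenylsilyl)oxy]propanoate | COC(=O)[C@@H](Oc1ccc2[nH]cc(CCNC(=O)C=C)c2c1)CO[Si](c1ccccc1)(c1ccccc1)C(C)(C)C | intermediate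
19 | N-{2-[5-({(S)-1-[(tert-butyldiphenylsilyl)oxy]-3-oxopropan-2-yl}oxy)-1H-indol-3-yl]ethyl}acrylamide | O=C[C@@H](Oc1ccc2[nH]cc(CCNC(=O)C=C)c2c1)CO[Si](c1ccccc1)(c1ccccc1)C(C)(C)C | intermediate
20 | N-{2-[5-({(1R,2S)-3-[(tert-butyldiphenylsilyl)oxy]-1-hydroxy-1-[4-hydroxy-3-(4-iodophenoxy)-5-methoxyphenyl]propan-2-yl}oxy)-1H-indol-3-yl]ethyl}acrylamide | C=CC(=O)NCCc1c[nH]c2ccc(O[C@@H](CO[Si](c3ccccc3)(c3ccccc3)C(C)(C)C)[C@H](O)c3cc(OC)c(O)c(Oc4ccc(I)cc4)c3)cc12 | intermediate
21 | (7R,8S,E)-21-membered macrolactam of the target with the C-9 primary hydroxyl as its tert-butyldiphenylsilyl ether | COc1cc2cc(c1O)Oc1ccc(cc1)/C=C/C(=O)NCCc1c[nH]c3ccc(cc13)O[C@@H](CO[Si](c1ccccc1)(c1ccccc1)C(C)(C)C)[C@@H]2O | intermediate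
22 | CNP0276372.1: (7R,8S,E)-macrocycle in which the serotonin 5-oxygen is bonded to C-8 of a guaiacylglycerol unit, the serotonin nitrogen carries an (E)-p-coumaroyl group and the coumaroyl 4-oxygen is bonded to C-5 of the guaiacyl ring | COc1cc2cc(c1O)Oc1ccc(cc1)/C=C/C(=O)NCCc1c[nH]c3ccc(cc13)O[C@@H](CO)[C@@H]2O | target

**Step count and risks**

Total steps: 11. Longest linear sequence: 8 steps (steps 4 to 11, from methyl (R)-glycerate 9); the ring A/ring B branch (steps 1 to 3) joins at step 9.

The three steps most likely to fail: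

Step 9 (the proposed new reaction). Para attack of the phenolate on a hindered aliphatic aldehyde may be slow at the low temperature needed to keep C-8 from epimerising and to avoid β-elimination of the silyloxy group, and the Felkin selectivity may be modest. The fallback uses known chemistry and replaces the phenolate by an arylzinc nucleophile, which is not basic. It sets out from 8. Iridium-catalysed C–H borylation (HBpin, then [Ir(OMe)(cod)]2, dtbpy, B2pin2, THF, 80 °C) takes place at the only C–H that is not next to a substituent, para to the hydroxyl, and gives 2-(4-iodophenoxy)-6-methoxy-4-(4,4,5,5-tetramethyl-1,3,2-dioxaborolan-2-yl)phenol F1. Cleavage of the pinacol ester through its diethanolamine adduct (diethanolamine, Et2O; then dilute HCl) gives [4-hydroxy-3-(4-iodophenoxy)-5-methoxyphenyl]boronic acid F2. Boron-to-zinc exchange with excess Et2Zn (toluene, 60 °C) followed by amino-alcohol-promoted aryl transfer to aldehyde 19 at −10 °C, under Felkin control that can be reinforced by the matched enantiomer of the ligand, comes back to the route at 20.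

Step 10. The Heck macrocyclisation may give oligomers or stall on the electron-rich aryl iodide. The fallback closes the same (E)-cinnamamide by olefin metathesis. It sets out from 20: Suzuki–Miyaura vinylation of the aryl iodide (potassium vinyltrifluoroborate, PdCl2(dppf), Et3N, n-PrOH, 80 °C) gives N-{2-[5-({(1R,2S)-3-[(tert-butyldiphenylsilyl)oxy]-1-hydroxy-1-[4-hydroxy-3-methoxy-5-(4-vinylphenoxy)phenyl]propan-2-yl}oxy)-1H-indol-3-yl]ethyl}acrylamide F3. Ring-closing metathesis between the styrene and the acrylamide (Hoveyda–Grubbs II, toluene, 80 °C, 1 mM) comes back at 21.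

Step 5. The free aniline may react with the azodicarboxylate or be alkylated, and the activated α-hydroxy ester may eliminate. The fallback avoids any free amine at this stage and makes the aryl–nitrogen bond by palladium catalysis instead. It sets out from 10: Mitsunobu reaction with 4-iodophenol 4 gives methyl (S)-3-[(tert-butyldiphenylsilyl)oxy]-2-(4-iodophenoxy)propanoate F4. Coupling with benzophenone hydrazone (Pd(OAc)2, Xantphos, Cs2CO3, toluene, 90 °C) gives methyl (S)-3-[(tert-butyldiphenylsilyl)oxy]-2-{4-[2-(diphenylmethylidene)hydrazinyl]phenoxy}propanoate F5. F5 is put directly into the conditions of step 7 with TsOH·H2O added, so that hydrazone exchange with 15 and indolisation occur in the flask with loss of benzophenone; after acylation with 16 it comes back at 18.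

Further compounds

F1 | step 9 | 2-(4-iodophenoxy)-6-methoxy-4-(4,4,5,5-tetramethyl-1,3,2-dioxaborolan-2-yl)phenol | COc1cc(B2OC(C)(C)C(C)(C)O2)cc(Oc2ccc(I)cc2)c1O
F2 | step 9 | [4-hydroxy-3-(4-iodophenoxy)-5-methoxyphenyl]boronic acid | COc1cc(B(O)O)cc(Oc2ccc(I)cc2)c1O
F3 | step 10 | N-{2-[5-({(1R,2S)-3-[(tert-butyldiphenylsilyl)oxy]-1-hydroxy-1-[4-hydroxy-3-methoxy-5-(4-vinylphenoxy)phenyl]propan-2-yl}oxy)-1H-indol-3-yl]ethyl}acrylamide | C=CC(=O)NCCc1c[nH]c2ccc(O[C@@H](CO[Si](c3ccccc3)(c3ccccc3)C(C)(C)C)[C@H](O)c3cc(OC)c(O)c(Oc4ccc(C=C)cc4)c3)cc12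
F4 | step 5 | methyl (S)-3-[(tert-butyldiphenylsilyl)oxy]-2-(4-iodophenoxy)propanoate | COC(=O)[C@@H](Oc1ccc(I)cc1)CO[Si](c1ccccc1)(c1ccccc1)C(C)(C)C
F5 | step 5 | methyl (S)-3-[(tert-butyldiphenylsilyl)oxy]-2-{4-[2-(diphenylmethylidene)hydrazinyl]phenoxy}propanoate | COC(=O)[C@@H](Oc1ccc(NN=C(c2ccccc2)c2ccccc2)cc1)CO[Si](c1ccccc1)(c1ccccc1)C(C)(C)C
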